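**Retrosynthetic overview**

1. Endgame: the oxirane comes last, by epoxidation of the (E)-C4=C5 alkene of a ten-membered dienolide from its open face, after C8 angeloylation and exchange of the C13 silyl ether for the acetate.
2. Key disconnection: the lactone bond O–C6 and the ring bond C7–C8 are cut together, which unfolds the bicycle to an acyclic 2-(trimethylsilyl)ethyl 2,3-allenoate (C6=C7=C11, ester carbon C12) that ends in the C8 aldehyde.
3. Enabling feature: in the butenolide, C6–C7–C11 with C12 on C11 is a 2,3-allenoate at the right oxidation level, and its β-carbon C7 is the atom of the ten-membered ring bonded to carbinol C8. Attack of the C12 oxygen on C6 therefore leaves a C7–metal bond aimed at the C8 aldehyde, and the (E)-C4=C5 bond bars closure on the C1 ketone.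
4. The allene axis comes from a C6 propargylic carbonate (asymmetric alkynylation of an enal, then anti SN2′ carbonylation); C1–C6 come from geranyl acetate, C8–C10 with the C10 stereocenter from an anti crotylboration and hydroboration.
5. Ring order: butenolide and ten-membered carbocycle together (step 12), then the oxirane (step 15).

Key step: step 12

Remark: germacrane numbering is used throughout (C1 ketone, C4/C5 oxirane carbons, C6 lactone carbinol, C7=C11 butenolide alkene, C8 ester carbinol, C10 methyl-bearing methine, C12 lactone carbonyl, C13 acetoxymethyl carbon). The target is read as the (Z)-2-methylbut-2-enoate (angelate) with 4R,5R,6S,8S,10R, and the numbered starting materials and 2-(trimethylsilyl)ethyl chloroformate are taken as commercial.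

**Route**

Step 1
Reactants: 1 geranyl acetate
Product: 3 (2E)-3-methyl-6-oxohex-2-en-1-yl acetate, via 6,7-epoxygeranyl acetate 2 (not isolated)
Conditions: mCPBA (1.05 equiv), CH2Cl2, 0 °C; then H5IO6 (1.2 equiv), THF/H2O, 0 °C
Reagents that add atoms: 3-chloroperbenzoic acid (mCPBA), OOC(=O)c1cccc(Cl)c1
Why: The 6,7-alkene is the more electron-rich one (the 2,3-alkene is deactivated by the allylic acetate), so the Prilezhaev epoxidation should be regioselective, and periodic acid opens the oxirane and cleaves the glycol (Malaprade cleavage) to the aldehyde; no stereocenter is carried on.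

Step 2
Reactants: 3 (2E)-3-methyl-6-oxohex-2-en-1-yl acetate; 4 (E)-crotylboronic acid pinacol ester
Product: 5 (2E,6S,7R)-6-hydroxy-3,7-dimethylnona-2,8-dien-1-yl acetate
Conditions: (R)-TRIP phosphoric acid (5 mol %), toluene, −30 °C; aq NaHCO3 work-up
Reagents that add atoms: none
Why: Chiral phosphoric acid-catalysed crotylboration through a closed chair (Zimmerman–Traxler type) transition state: the (E)-crotyl geometry gives the anti adduct and the (R)-catalyst is expected to direct attack to the Re face of the aldehyde, which sets 7R (the future C10) and 6S (a carbinol that is oxidised in step 5).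

Step 3
Reactants: 5 (2E,6S,7R)-6-hydroxy-3,7-dimethylnona-2,8-dien-1-yl acetate
Product: 6 (2E,6S,7R)-6,9-dihydroxy-3,7-dimethylnon-2-en-1-yl acetate
Conditions: 9-BBN (2.5 equiv), THF, 0 °C to rt; then aq NaOAc, 30% H2O2, 0 °C to rt
Reagents that add atoms: hydrogen peroxide, OO
Why: Anti-Markovnikov hydroboration–oxidation: 9-BBN reacts with the monosubstituted alkene far faster than with the trisubstituted one, the buffered peroxide work-up should spare the acetate, and no stereocenter is touched.

Step 4
Reactants: 6 (2E,6S,7R)-6,9-dihydroxy-3,7-dimethylnon-2-en-1-yl acetate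
Product: 7 (2E,6S,7R)-6-hydroxy-3,7-dimethyl-9-(triethylsilyloxy)non-2-en-1-yl acetate
Conditions: Et3SiCl (1.05 equiv), imidazole, CH2Cl2, −78 to −40 °C
Reagents that add atoms: chlorotriethylsilane, CC[Si](Cl)(CC)CC
Why: Silylation under kinetic control at low temperature selects the primary over the secondary hydroxyl group.

Step 5
Reactants: 7 (2E,6S,7R)-6-hydroxy-3,7-dimethyl-9-(triethylsilyloxy)non-2-en-1-yl acetate
Product: 8 (2E,7R)-3,7-dimethyl-6-oxo-9-(triethylsilyloxy)non-2-en-1-yl acetate
Conditions: Dess–Martin periodinane (1.3 equiv), NaHCO3, CH2Cl2, 0 °C to rt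
Reagents that add atoms: none
Why: Dess–Martin oxidation of the secondary alcohol under buffered, non-basic conditions should give the ketone without epimerising the adjacent methyl-bearing C10.

Step 6
Reactants: 8 (2E,7R)-3,7-dimethyl-6-oxo-9-(triethylsilyloxy)non-2-en-1-yl acetate
Product: 9 (3R,7E)-9-hydroxy-3,7-dimethyl-1-(triethylsilyloxy)non-7-en-4-one
Conditions: K2CO3 (0.3 equiv), MeOH, 0 °C, short reaction time
Reagents that add atoms: none
Why: Base-catalysed transesterification (methanolysis) removes the allylic acetate faster than it attacks the triethylsilyl ether or enolises the ketone.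

Step 7
Reactants: 9 (3R,7E)-9-hydroxy-3,7-dimethyl-1-(triethylsilyloxy)non-7-en-4-one
Product: 10 (2E,7R)-3,7-dimethyl-6-oxo-9-(triethylsilyloxy)non-2-enal
Conditions: MnO2 (20 equiv), CH2Cl2, rt
Reagents that add atoms: none
Why: MnO2 oxidises only the allylic alcohol and keeps the (E)-geometry of the enal.

Step 8
Reactants: 10 (2E,7R)-3,7-dimethyl-6-oxo-9-(triethylsilyloxy)non-2-enal; 11 tert-butyldimethyl(prop-2-yn-1-yloxy)silane
Product: 12 (3R,7E,9S)-12-(tert-butyldimethylsilyloxy)-9-hydroxy-3,7-dimethyl-1-(triethylsilyloxy)dodec-7-en-10-yn-4-one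
Conditions: Me2Zn (3 equiv), (R,R)-ProPhenol (20 mol %), Ph3P=O (40 mol %), toluene, 0 °C; aq NH4Cl work-up
Reagents that add atoms: none
Why: Catalytic asymmetric alkynylation (dinuclear zinc–ProPhenol catalysis, well suited to enals) adds the zinc acetylide to the aldehyde and not to the ketone; the (R,R)-ligand is expected to deliver it to the Re face and so set 9S (C6 in germacrane numbering).

Step 9
Reactants: 12 (3R,7E,9S)-12-(tert-butyldimethylsilyloxy)-9-hydroxy-3,7-dimethyl-1-(triethylsilyloxy)dodec-7-en-10-yn-4-one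
Product: 13 (4S,5E,10R)-1-(tert-butyldimethylsilyloxy)-6,10-dimethyl-9-oxo-12-(triethylsilyloxy)dodec-5-en-2-yn-4-yl 2-(trimethylsilyl)ethyl carbonate
Conditions: ClCO2CH2CH2SiMe3 (1.5 equiv), pyridine, DMAP (10 mol %), CH2Cl2, 0 °C
Reagents that add atoms: 2-(trimethylsilyl)ethyl chloroformate, C[Si](C)(C)CCOC(Cl)=O
Why: Acylation of the secondary alcohol gives a carbonate, the leaving group of choice at this allylic and propargylic position because a sulfonate would ionise; the stereocenter is not touched.

Step 10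
Reactants: 13 (4S,5E,10R)-1-(tert-butyldimethylsilyloxy)-6,10-dimethyl-9-oxo-12-(triethylsilyloxy)dodec-5-en-2-yn-4-yl 2-(trimethylsilyl)ethyl carbonate
Product: 14 (4S,5E,10R)-1-(tert-butyldimethylsilyloxy)-6,10-dimethyl-9,12-dioxododec-5-en-2-yn-4-yl 2-(trimethylsilyl)ethyl carbonate
Conditions: (COCl)2 (4 equiv), DMSO (8 equiv), CH2Cl2, −78 to −35 °C; then Et3N (12 equiv), −78 to 0 °C
Reagents that add atoms: none
Why: Under Swern conditions the chlorosulfonium salt cleaves a primary triethylsilyl ether and oxidises it to the aldehyde in one operation, while the tert-butyldimethylsilyl ether, the carbonate and both stereocenters should survive at low temperature.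

Step 11
Reactants: 14 (4S,5E,10R)-1-(tert-butyldimethylsilyloxy)-6,10-dimethyl-9,12-dioxododec-5-en-2-yn-4-yl 2-(trimethylsilyl)ethyl carbonate
Product: 15 2-(trimethylsilyl)ethyl (aR,5E,10R)-2-[(tert-butyldimethylsilyloxy)methyl]-6,10-dimethyl-9,12-dioxododeca-2,3,5-trienoate
Conditions: Pd(PPh3)4 (5 mol %), CO (5 bar), THF, 25 °C
Reagents that add atoms: carbon monoxide, [C-]#[O+]
Why: Decarboxylative carbonylation of a propargylic carbonate: zerovalent palladium attacks C11 anti to the leaving group (SN2′ oxidative addition), CO inserts with retention and the liberated silylethoxide captures the acylpalladium species, so the 4S carbonate should give the (aR)-allene by centre-to-axis transfer.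

Step 12
Reactants: 15 2-(trimethylsilyl)ethyl (aR,5E,10R)-2-[(tert-butyldimethylsilyloxy)methyl]-6,10-dimethyl-9,12-dioxododeca-2,3,5-trienoate
Product: 17 (6R,8S,10R)-13-(tert-butyldimethylsilyloxy)-8-hydroxy-1-oxogermacra-4(E),7(11)-dien-12,6-olide, via 8-O-trimethylsilyl ether 16 (not isolated)
Conditions: Pd(MeCN)4(OTf)2 (10 mol %), 2,2′-bipyridine (11 mol %), 2,6-di-tert-butyl-4-methylpyridine (20 mol %), 4 Å MS, ClCH2CH2Cl, 30 °C, 15 added over 12 h (final 0.002 M); then 1 M aq citric acid, THF, 0 °C
Reagents that add atoms: none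
Why: Proposed new method: the dicationic bipyridine complex of divalent palladium binds the C6=C7 bond of the allene on the face opposite the ester, the C12 carbonyl oxygen attacks C6 in an anti oxypalladation (the step known from lactonization and coupling–cyclization of 2,3-allenoic acids and esters with palladium, gold, silver and iodine electrophiles), and the oxocarbenium ion loses its 2-(trimethylsilyl)ethyl group as ethylene and Me3SiOTf, so that the C7-vinylpalladium butenolide arises without a proton that could cleave the C7–Pd bond. This intermediate has no β-hydrogen that it can eliminate, so it should persist until the C8 aldehyde inserts into the C7–Pd bond (carbonyl 1,2-insertion into cationic bipyridine-ligated vinylpalladium species is known for five- and six-membered rings, and the closest known ten-membered closure is the Nozaki–Hiyama–Kishi addition of a vinylchromium reagent), after which Me3SiOTf silylates the palladium alkoxide to 16 and returns the catalyst. The butenolide closes in a 5-endo-trig mode at C6 and the carbocycle in a 10-exo-trig mode at C8. C6 is set by axis-to-centre transfer, because the ester oxygen can reach C6 only on the side of the allene on which C12 lies, so the (aR)-axis gives the 6R lactone; C8 should be set by the ring-closing transition state, in which only the 8S arrangement keeps C8–H in the butenolide plane beside the C13 substituent (minimal allylic 1,3-strain) while C5 and C9 leave the butenolide on opposite faces. The step needs aldehyde-over-ketone selectivity, and the (E)-C4=C5 bond secures it, since closure on the C1 ketone would demand a trans-cycloheptene whereas the trans-cyclodecene is unstrained. Protodepalladation and the [1,5]-hydrogen shift of the vinylallene are held back by the proton-free silyl relay, the hindered pyridine and the low temperature.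

Step 13
Reactants: 17 (6R,8S,10R)-13-(tert-butyldimethylsilyloxy)-8-hydroxy-1-oxogermacra-4(E),7(11)-dien-12,6-olide; 18 angelic acid
Product: 20 (6R,8S,10R)-8-angeloyloxy-13-(tert-butyldimethylsilyloxy)-1-oxogermacra-4(E),7(11)-dien-12,6-olide, via mixed anhydride 19 (not isolated)
Conditions: 18 (3 equiv), 2,4,6-trichlorobenzoyl chloride (3 equiv), Et3N (6 equiv), toluene, rt; then 17, 70 °C
Reagents that add atoms: none
Why: Yamaguchi-type esterification through the mixed anhydride without DMAP should acylate the hindered allylic alcohol while keeping the (Z)-geometry of the angelate; C8 is not inverted.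

Step 14
Reactants: 20 (6R,8S,10R)-8-angeloyloxy-13-(tert-butyldimethylsilyloxy)-1-oxogermacra-4(E),7(11)-dien-12,6-olide
Product: 22 (6R,8S,10R)-13-acetoxy-8-angeloyloxy-1-oxogermacra-4(E),7(11)-dien-12,6-olide, via 13-alcohol 21 (not isolated)
Conditions: HF·pyridine, pyridine/THF, 0 °C to rt; then Ac2O (10 equiv), DMAP (10 mol %), 0 °C to rt
Reagents that add atoms: acetic anhydride, CC(=O)OC(C)=O
Why: Fluoride cleaves the primary silyl ether and the liberated allylic alcohol is acetylated in the same flask; the esters, the ketone and the stereocenters should be stable to these conditions.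

Step 15
Reactants: 22 (6R,8S,10R)-13-acetoxy-8-angeloyloxy-1-oxogermacra-4(E),7(11)-dien-12,6-olide
Product: 23 (4R,5R,6S,8S,10R)-13-acetoxy-8-angeloyloxy-4,5-epoxy-1-oxogermacr-7(11)-en-12,6-olide (target)
Conditions: mCPBA (1.2 equiv), NaHCO3, CH2Cl2, 0 °C
Reagents that add atoms: 3-chloroperbenzoic acid (mCPBA), OOC(=O)c1cccc(Cl)c1
Why: Prilezhaev epoxidation: the isolated trisubstituted C4=C5 alkene is far more electron-rich than the two conjugated alkenes, and in the conformer with C6–H eclipsing the alkene plane (minimal allylic 1,3-strain against the C4 methyl group) the ring covers one face, so the peracid should attack the open face syn to the lactone oxygen and set 4R,5R.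

**Compound list**

1 | geranyl acetate, (2E)-3,7-dimethylocta-2,6-dien-1-yl acetate | CC(=O)OC/C=C(\C)CCC=C(C)C | starting material
2 | 6,7-epoxygeranyl acetate, (2E)-5-(3,3-dimethyloxiran-2-yl)-3-methylpent-2-en-1-yl acetate (racemic at the oxirane) | CC(=O)OC/C=C(\C)CCC1OC1(C)C | intermediate
3 | (2E)-3-methyl-6-oxohex-2-en-1-yl acetate | O=CCC/C(C)=C/COC(C)=O | intermediate
4 | (E)-crotylboronic acid pinacol ester, 2-[(2E)-but-2-en-1-yl]-4,4,5,5-tetramethyl-1,3,2-dioxaborolane | C/C=C/CB1OC(C)(C)C(C)(C)O1 | starting material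
5 | (2E,6S,7R)-6-hydroxy-3,7-dimethylnona-2,8-dien-1-yl acetate | C=C[C@@H](C)[C@@H](O)CC/C(C)=C/COC(C)=O | intermediate
6 | (2E,6S,7R)-6,9-dihydroxy-3,7-dimethylnon-2-en-1-yl acetate | OCC[C@@H](C)[C@@H](O)CC/C(C)=C/COC(C)=O | intermediate
7 | (2E,6S,7R)-6-hydroxy-3,7-dimethyl-9-(triethylsilyloxy)non-2-en-1-yl acetate | CC[Si](CC)(CC)OCC[C@@H](C)[C@@H](O)CC/C(C)=C/COC(C)=O | intermediate
8 | (2E,7R)-3,7-dimethyl-6-oxo-9-(triethylsilyloxy)non-2-en-1-yl acetate | CC[Si](CC)(CC)OCC[C@@H](C)C(=O)CC/C(C)=C/COC(C)=O | intermediate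
9 | (3R,7E)-9-hydroxy-3,7-dimethyl-1-(triethylsilyloxy)non-7-en-4-one | CC[Si](CC)(CC)OCC[C@@H](C)C(=O)CC/C(C)=C/CO | intermediate
10 | (2E,7R)-3,7-dimethyl-6-oxo-9-(triethylsilyloxy)non-2-enal | CC[Si](CC)(CC)OCC[C@@H](C)C(=O)CC/C(C)=C/C=O | intermediate
11 | tert-butyldimethyl(prop-2-yn-1-yloxy)silane | C#CCO[Si](C)(C)C(C)(C)C | starting material
12 | (3R,7E,9S)-12-(tert-butyldimethylsilyloxy)-9-hydroxy-3,7-dimethyl-1-(triethylsilyloxy)dodec-7-en-10-yn-4-one | CC[Si](CC)(CC)OCC[C@@H](C)C(=O)CC/C(C)=C/[C@H](O)C#CCO[Si](C)(C)C(C)(C)C | intermediate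
13 | (4S,5E,10R)-1-(tert-butyldimethylsilyloxy)-6,10-dimethyl-9-oxo-12-(triethylsilyloxy)dodec-5-en-2-yn-4-yl 2-(trimethylsilyl)ethyl carbonate | CC[Si](CC)(CC)OCC[C@@H](C)C(=O)CC/C(C)=C/[C@H](OC(=O)OCC[Si](C)(C)C)C#CCO[Si](C)(C)C(C)(C)C | intermediate
14 | (4S,5E,10R)-1-(tert-butyldimethylsilyloxy)-6,10-dimethyl-9,12-dioxododec-5-en-2-yn-4-yl 2-(trimethylsilyl)ethyl carbonate | O=CC[C@@H](C)C(=O)CC/C(C)=C/[C@H](OC(=O)OCC[Si](C)(C)C)C#CCO[Si](C)(C)C(C)(C)C | intermediate
15 | 2-(trimethylsilyl)ethyl (aR,5E,10R)-2-[(tert-butyldimethylsilyloxy)methyl]-6,10-dimethyl-9,12-dioxododeca-2,3,5-trienoate (allene C6=C7=C11, aldehyde C8) | O=CC[C@@H](C)C(=O)CC/C(C)=C/C([H])=[C@]=C(CO[Si](C)(C)C(C)(C)C)C(=O)OCC[Si](C)(C)C | intermediate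
16 | (6R,8S,10R)-13-(tert-butyldimethylsilyloxy)-1-oxo-8-(trimethylsilyloxy)germacra-4(E),7(11)-dien-12,6-olide | C[Si](C)(C)O[C@H]1C[C@@H](C)C(=O)CC/C(C)=C/[C@H]2OC(=O)C(CO[Si](C)(C)C(C)(C)C)=C12 | intermediate
17 | (6R,8S,10R)-13-(tert-butyldimethylsilyloxy)-8-hydroxy-1-oxogermacra-4(E),7(11)-dien-12,6-olide (ten-membered carbocycle fused at C6–C7 to the butenolide) | O[C@H]1C[C@@H](C)C(=O)CC/C(C)=C/[C@H]2OC(=O)C(CO[Si](C)(C)C(C)(C)C)=C12 | intermediate
18 | angelic acid, (2Z)-2-methylbut-2-enoic acid | C/C=C(/C)C(=O)O | starting material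
19 | (2Z)-2-methylbut-2-enoic 2,4,6-trichlorobenzoic anhydride | C/C=C(/C)C(=O)OC(=O)c1c(Cl)cc(Cl)cc1Cl | intermediate
20 | (6R,8S,10R)-8-angeloyloxy-13-(tert-butyldimethylsilyloxy)-1-oxogermacra-4(E),7(11)-dien-12,6-olide | C/C=C(/C)C(=O)O[C@H]1C[C@@H](C)C(=O)CC/C(C)=C/[C@H]2OC(=O)C(CO[Si](C)(C)C(C)(C)C)=C12 | intermediate
21 | (6R,8S,10R)-8-angeloyloxy-13-hydroxy-1-oxogermacra-4(E),7(11)-dien-12,6-olide | C/C=C(/C)C(=O)O[C@H]1C[C@@H](C)C(=O)CC/C(C)=C/[C@H]2OC(=O)C(CO)=C12 | intermediate
22 | (6R,8S,10R)-13-acetoxy-8-angeloyloxy-1-oxogermacra-4(E),7(11)-dien-12,6-olide | C/C=C(/C)C(=O)O[C@H]1C[C@@H](C)C(=O)CC/C(C)=C/[C@H]2OC(=O)C(COC(C)=O)=C12 | intermediate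
23 | (4R,5R,6S,8S,10R)-13-acetoxy-8-angeloyloxy-4,5-epoxy-1-oxogermacr-7(11)-en-12,6-olide (CNP0229937.2) | C/C=C(/C)C(=O)O[C@H]1C[C@@H](C)C(=O)CC[C@@]2(C)O[C@@H]2[C@H]2OC(=O)C(COC(C)=O)=C12 | target

**Summary**

Total step count: 15. Longest linear sequence: 15 steps (from geranyl acetate 1).

Steps most likely to fail:

1. Step 12 (Proposed new method). The vinylpalladium intermediate may be protonated, may dimerize, or the vinylallene may cyclize on its own before the slow ten-membered carbonyl insertion takes place. Fallback, from 15: iodine (1.2 equiv) with NaHCO3 in MeCN/H2O at 0 °C should bring about the known iodolactonization of the 2,3-allenoate, with the same anti addition and the same axis-to-centre transfer, the silylethyl group leaving as ethylene and trimethylsilanol. This gives (5R)-3-[(tert-butyldimethylsilyloxy)methyl]-5-[(1E,6R)-2,6-dimethyl-5,8-dioxooct-1-en-1-yl]-4-iodofuran-2(5H)-one F1. Treatment of this iodide with CrCl2 (6 equiv) and NiCl2 (2 mol %) in degassed DMSO/THF at 0.002 M should then close the ten-membered ring by Nozaki–Hiyama–Kishi addition of the C7 vinylchromium species to the C8 aldehyde, which the ketone tolerates; aqueous work-up returns to the route at 17.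

2. Step 11. Axial purity may erode through equilibration of the allenylpalladium intermediates, or the doubly activated carbonate may ionize before the anti oxidative addition. Fallback, from 10: the stereochemical burden is moved from centre-to-axis transfer to ligand control. Alkynylation of 10 with 11 and Me2Zn in the presence of racemic ProPhenol gives the C9-epimeric alcohol (3R,7E,9RS)-12-(tert-butyldimethylsilyloxy)-9-hydroxy-3,7-dimethyl-1-(triethylsilyloxy)dodec-7-en-10-yn-4-one F2. Acylation as in step 9 gives the epimeric carbonate (4RS,5E,10R)-1-(tert-butyldimethylsilyloxy)-6,10-dimethyl-9-oxo-12-(triethylsilyloxy)dodec-5-en-2-yn-4-yl 2-(trimethylsilyl)ethyl carbonate F3, and Swern treatment as in step 10 gives the epimeric aldehyde (4RS,5E,10R)-1-(tert-butyldimethylsilyloxy)-6,10-dimethyl-9,12-dioxododec-5-en-2-yn-4-yl 2-(trimethylsilyl)ethyl carbonate F4. A stereoconvergent carbonylation under CO with Pd2(dba)3 and the antipode of the chiral bisphosphine ECNU-Phos that leads to the (aR)-allene, a known enantioselective carbonylation of racemic secondary propargylic carbonates to 2,3-allenoates, then returns to the route at 15.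

3. Step 13. The angeloyl group may isomerize from Z to E (tiglate) in the hot, basic acylation of the hindered C8 hydroxyl group, and C10 may epimerize. Fallback, from 17: esterification with 2-[bis(2,2,2-trifluoroethoxy)phosphoryl]propanoic acid (DCC, DMAP, CH2Cl2, 0 °C) gives (6R,8S,10R)-13-(tert-butyldimethylsilyloxy)-1-oxogermacra-4(E),7(11)-dien-12,6-olid-8-yl 2-[bis(2,2,2-trifluoroethoxy)phosphoryl]propanoate F5. A Still–Gennari olefination with acetaldehyde (KHMDS, 18-crown-6, THF, −78 °C) then builds the (Z)-2-methylbut-2-enoate on the molecule and returns to the route at 20.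

Further compounds
F1 | step 12 | (5R)-3-[(tert-butyldimethylsilyloxy)methyl]-5-[(1E,6R)-2,6-dimethyl-5,8-dioxooct-1-en-1-yl]-4-iodofuran-2(5H)-one | O=CC[C@@H](C)C(=O)CC/C(C)=C/[C@H]1OC(=O)C(CO[Si](C)(C)C(C)(C)C)=C1I
F2 | step 11 | (3R,7E,9RS)-12-(tert-butyldimethylsilyloxy)-9-hydroxy-3,7-dimethyl-1-(triethylsilyloxy)dodec-7-en-10-yn-4-one | CC[Si](CC)(CC)OCC[C@@H](C)C(=O)CC/C(C)=C/C(O)C#CCO[Si](C)(C)C(C)(C)C
F3 | step 11 | (4RS,5E,10R)-1-(tert-butyldimethylsilyloxy)-6,10-dimethyl-9-oxo-12-(triethylsilyloxy)dodec-5-en-2-yn-4-yl 2-(trimethylsilyl)ethyl carbonate | CC[Si](CC)(CC)OCC[C@@H](C)C(=O)CC/C(C)=C/C(OC(=O)OCC[Si](C)(C)C)C#CCO[Si](C)(C)C(C)(C)C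
F4 | step 11 | (4RS,5E,10R)-1-(tert-butyldimethylsilyloxy)-6,10-dimethyl-9,12-dioxododec-5-en-2-yn-4-yl 2-(trimethylsilyl)ethyl carbonate | O=CC[C@@H](C)C(=O)CC/C(C)=C/C(OC(=O)OCC[Si](C)(C)C)C#CCO[Si](C)(C)C(C)(C)C
F5 | step 13 | (6R,8S,10R)-13-(tert-butyldimethylsilyloxy)-1-oxogermacra-4(E),7(11)-dien-12,6-olid-8-yl 2-[bis(2,2,2-trifluoroethoxy)phosphoryl]propanoate | CC(C(=O)O[C@H]1C[C@@H](C)C(=O)CC/C(C)=C/[C@H]2OC(=O)C(CO[Si](C)(C)C(C)(C)C)=C12)P(=O)(OCC(F)(F)F)OCC(F)(F)F
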